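**Plan**

Atom labels follow benzofuran numbering: O1, C2, C3, C3a, C4–C7, C7a. Ring A is the six-membered ring and ring B the dihydrofuran.
Retrosynthesis: the two C5–prenyl bonds are cut first, then the O4 benzyl ether and the C–OH bond of the 2-hydroxypropan-2-yl group. Bonds C3–C3a and O1–C2 of ring B are then cut together, and the C7–acyl bond last.
Enabling feature: ring B joins ring carbon C3a to its neighbouring oxygen O1 through the CH2 C3 and the stereocentre C2, and the side chain on C2 is a hydrated isopropenyl group. C3, C2 and that chain are therefore the five carbons of an isoprene 1,4-bis-electrophile, which a palladium [3+2] allylic annulation can attach to an acylphloroglucinol.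
Forward: ring A begins as the phloroglucinol arene (acylation, para O-benzylation). Ring B is closed onto it by C-allylation then O-allylation in one flask. After hydration and debenzylation, ring A becomes the gem-diprenyl dienone in the last step.
Stereochemistry: the single stereocentre C2 (R) is set by the chiral diphosphine on palladium during the ring-closing O-allylation, and no later step breaks a bond at C2.

Key step: step 6

Assumption: the (1R,2R) ligand is taken as the enantiomer that gives 2R; if the first run shows the opposite sense, the (1S,2S) ligand is used and nothing else changes.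

**Route**

Step 1
Reactants: 1 phloroglucinol (benzene-1,3,5-triol); 2 3-methylbutanoyl chloride
Product: 3 3-methyl-1-(2,4,6-trihydroxyphenyl)butan-1-one
Conditions: AlCl3 (3 equiv), CH2Cl2/MeNO2, 0 °C to 40 °C; aq HCl work-up
Reagents that add atoms: none
Why: Friedel–Crafts acylation of a threefold-activated arene whose three ring positions are equivalent; the aluminium-bound aryl ketone is deactivated, so the reaction should stop after one acyl group.

Step 2
Reactants: 3 3-methyl-1-(2,4,6-trihydroxyphenyl)butan-1-one; 4 benzyl bromide
Product: 5 1-[4-(benzyloxy)-2,6-dihydroxyphenyl]-3-methylbutan-1-one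
Conditions: BnBr (1.0 equiv), K2CO3 (1.0 equiv), DMF, 0 °C to rt
Reagents that add atoms: none
Why: Williamson etherification; the hydroxyl para to the acyl group is the most acidic (vinylogous carboxylic acid) and the only one not held in a hydrogen bond to the ketone, so one equivalent of weak base and halide should alkylate it in preference to the two ortho hydroxyls.

Step 3
Reactants: 6 3-methylbut-2-en-1-ol
Product: 7 methyl 3-methylbut-2-en-1-yl carbonate
Conditions: ClCO2Me (1.2 equiv), pyridine (1.5 equiv), CH2Cl2, 0 °C
Reagents that add atoms: methyl chloroformate, COC(Cl)=O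
Why: O-acylation of a primary allylic alcohol by a chloroformate (carbonate formation) under mild base, which places the better of the two later leaving groups on the CH2 next to the alkene CH.

Step 4
Reactants: 7 methyl 3-methylbut-2-en-1-yl carbonate
Product: 8 (2E)-4-hydroxy-3-methylbut-2-en-1-yl methyl carbonate
Conditions: SeO2 (0.3 equiv), t-BuOOH (70 % aq, 2.5 equiv), salicylic acid (10 mol %), CH2Cl2, rt
Reagents that add atoms: selenium dioxide, O=[Se]=O; tert-butyl hydroperoxide, CC(C)(C)OO
Why: selenium dioxide allylic oxidation (ene reaction followed by [2,3]-sigmatropic shift), which on a trisubstituted alkene oxidises the methyl group trans to the chain and so should give the E allylic alcohol, the selectivity this oxidation shows with prenyl esters; the hydroperoxide recycles the selenium.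

Step 5
Reactants: 8 (2E)-4-hydroxy-3-methylbut-2-en-1-yl methyl carbonate
Product: 9 (2E)-4-[(methoxycarbonyl)oxy]-2-methylbut-2-en-1-yl acetate
Conditions: Ac2O (1.5 equiv), pyridine, DMAP (5 mol %), CH2Cl2, 0 °C to rt
Reagents that add atoms: acetic anhydride, CC(=O)OC(C)=O
Why: DMAP-catalysed acetylation of a primary alcohol; the methyl carbonate is untouched, so the product carries two allylic leaving groups of clearly different ionisation rate.

Step 6
Reactants: 5 1-[4-(benzyloxy)-2,6-dihydroxyphenyl]-3-methylbutan-1-one; 9 (2E)-4-[(methoxycarbonyl)oxy]-2-methylbut-2-en-1-yl acetate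
Product: 11 1-[(2R)-4-(benzyloxy)-6-hydroxy-2-(prop-1-en-2-yl)-2,3-dihydro-1-benzofuran-7-yl]-3-methylbutan-1-one, via C-allylated allylic acetate 10 (not isolated)
Conditions: Pd2(dba)3·CHCl3 (2.5 mol %), N,N'-[(1R,2R)-cyclohexane-1,2-diyl]bis[2-(diphenylphosphanyl)benzamide] (7.5 mol %), 5 (1.2 equiv), 9 (1.0 equiv), degassed CH2Cl2 (0.05 M), rt then 40 °C
Reagents that add atoms: none
Why: Tsuji–Trost cascade: zerovalent palladium ionises the allylic carbonate of 9 first (the better leaving group, lost as CO2 and methoxide), the methoxide deprotonates 5, and the phenoxide, a vinylogous 1,3-dicarbonyl nucleophile, attacks the unsubstituted CH2 terminus of the π-allyl complex through its free ring carbon to give 10, any O-allyl ether being re-ionised by the catalyst so that material drains to the irreversible C–C bond (C3–C3a). The catalyst then ionises the allylic acetate of 10, and the one phenol oxygen beside the new chain closes ring B by 5-exo attack on the substituted terminus of the 2-methyl π-allyl complex (bond O1–C2), the 7-endo alternative at the CH2 terminus being disfavoured, which leaves the isopropenyl group on C2. The closest known reaction type is the palladium-catalysed asymmetric allylic alkylation–etherification ([3+2] annulation) of 1,3-dicarbonyl compounds and phenols with but-2-ene-1,4-diyl bis-electrophiles, together with the asymmetric cyclisation of ortho-(4-acyloxy-3-methylbut-2-enyl)phenols to 2-isopropenyl-2,3-dihydrobenzofurans. C2 is set in this ring closure by the chiral diphosphine: the acetic acid released keeps π–σ–π interconversion of the diastereomeric π-allyl complexes faster than cyclisation, so the ligand pocket decides which face the oxygen attacks. The step needs carbonate-before-acetate ionisation (secured by leaving-group ability), a single C-allylation (the two free ring carbons of 5 are equivalent and 9 is the limiting reagent) and ring fusion on the oxygen ortho to the acyl group (the benzyl ether blocks the other neighbouring oxygen).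

Step 7
Reactants: 11 1-[(2R)-4-(benzyloxy)-6-hydroxy-2-(prop-1-en-2-yl)-2,3-dihydro-1-benzofuran-7-yl]-3-methylbutan-1-one
Product: 12 1-[(2R)-4-(benzyloxy)-6-hydroxy-2-(2-hydroxypropan-2-yl)-2,3-dihydro-1-benzofuran-7-yl]-3-methylbutan-1-one
Conditions: Co(acac)2 (20 mol %), PhSiH3 (2.5 equiv), O2 (1 atm), THF, rt
Reagents that add atoms: dioxygen, O=O
Why: Mukaiyama hydration, in which a cobalt hydride passes a hydrogen atom to the CH2 end of the 1,1-disubstituted alkene, O2 traps the tertiary radical and the silane reduces the peroxide to the Markovnikov tertiary alcohol; no bond at C2 is broken, so its configuration is kept, and the benzyl ether, ketone and hydrogen-bonded phenol should be inert.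

Step 8
Reactants: 12 1-[(2R)-4-(benzyloxy)-6-hydroxy-2-(2-hydroxypropan-2-yl)-2,3-dihydro-1-benzofuran-7-yl]-3-methylbutan-1-one
Product: 13 1-[(2R)-4,6-dihydroxy-2-(2-hydroxypropan-2-yl)-2,3-dihydro-1-benzofuran-7-yl]-3-methylbutan-1-one
Conditions: H2 (1 atm), Pd/C (10 % palladium on carbon, 10 mol %), EtOAc, rt
Reagents that add atoms: none
Why: catalytic hydrogenolysis of a benzyl aryl ether at a stage where no alkene remains; the O1–C2 bond of ring B is not benzylic and the electron-rich, hydrogen-bonded aryl ketone should not be reduced under one atmosphere of hydrogen.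

Step 9
Reactants: 13 1-[(2R)-4,6-dihydroxy-2-(2-hydroxypropan-2-yl)-2,3-dihydro-1-benzofuran-7-yl]-3-methylbutan-1-one; 14 1-bromo-3-methylbut-2-ene (prenyl bromide)
Product: 16 (2R)-6-hydroxy-2-(2-hydroxypropan-2-yl)-7-(3-methylbutanoyl)-5,5-bis(3-methylbut-2-en-1-yl)-2,3-dihydro-1-benzofuran-4(5H)-one, via monoprenylated phenol 15 (not isolated)
Conditions: 14 (2.5 equiv), NaOMe (3 equiv), MeOH, 0 °C to rt; then 1 M HCl, 0 °C
Reagents that add atoms: none
Why: base-mediated alkylative dearomatisation of a phloroglucinol (the reaction type that converts acylphloroglucinols into lupulone-type gem-diprenyl compounds): the phenoxide reacts through C5, the only unsubstituted ring carbon and the one flanked by two oxygens, first to 15 and then again at the same carbon, because the second alkylation gives the stabilised enolised β-triketone in which ring A is a cyclohexadienone; the protic solvent favours C- over O-alkylation, and the tertiary alcohol and C2 are not affected.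

**Compound list**

1 | phloroglucinol (benzene-1,3,5-triol) | Oc1cc(O)cc(O)c1 | starting material
2 | 3-methylbutanoyl chloride | CC(C)CC(Cl)=O | starting material
3 | 3-methyl-1-(2,4,6-trihydroxyphenyl)butan-1-one | CC(C)CC(=O)c1c(O)cc(O)cc1O | intermediate
4 | benzyl bromide | BrCc1ccccc1 | starting material
5 | 1-[4-(benzyloxy)-2,6-dihydroxyphenyl]-3-methylbutan-1-one | CC(C)CC(=O)c1c(O)cc(OCc2ccccc2)cc1O | intermediate
6 | 3-methylbut-2-en-1-ol | CC(C)=CCO | starting material
7 | methyl 3-methylbut-2-en-1-yl carbonate | COC(=O)OCC=C(C)C | intermediate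
8 | (2E)-4-hydroxy-3-methylbut-2-en-1-yl methyl carbonate | COC(=O)OC/C=C(C)/CO | intermediate
9 | (2E)-4-[(methoxycarbonyl)oxy]-2-methylbut-2-en-1-yl acetate | CC(=O)OC/C(C)=C/COC(=O)OC | intermediate
10 | (2E)-4-[6-(benzyloxy)-2,4-dihydroxy-3-(3-methylbutanoyl)phenyl]-2-methylbut-2-en-1-yl acetate | CC(=O)OC/C(C)=C/Cc1c(O)c(C(=O)CC(C)C)c(O)cc1OCc1ccccc1 | intermediate
11 | 1-[(2R)-4-(benzyloxy)-6-hydroxy-2-(prop-1-en-2-yl)-2,3-dihydro-1-benzofuran-7-yl]-3-methylbutan-1-one | CC(C)CC(=O)c1c(O)cc(OCc2ccccc2)c2c1O[C@@H](C(C)=C)C2 | intermediate
12 | 1-[(2R)-4-(benzyloxy)-6-hydroxy-2-(2-hydroxypropan-2-yl)-2,3-dihydro-1-benzofuran-7-yl]-3-methylbutan-1-one | CC(C)CC(=O)c1c(O)cc(OCc2ccccc2)c2c1O[C@@H](C(C)(C)O)C2 | intermediate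
13 | 1-[(2R)-4,6-dihydroxy-2-(2-hydroxypropan-2-yl)-2,3-dihydro-1-benzofuran-7-yl]-3-methylbutan-1-one | CC(C)CC(=O)c1c(O)cc(O)c2c1O[C@@H](C(C)(C)O)C2 | intermediate
14 | 1-bromo-3-methylbut-2-ene (prenyl bromide) | CC(C)=CCBr | starting material
15 | 1-[(2R)-4,6-dihydroxy-2-(2-hydroxypropan-2-yl)-5-(3-methylbut-2-en-1-yl)-2,3-dihydro-1-benzofuran-7-yl]-3-methylbutan-1-one | CC(C)CC(=O)c1c(O)c(CC=C(C)C)c(O)c2c1O[C@@H](C(C)(C)O)C2 | intermediate
16 | (2R)-6-hydroxy-2-(2-hydroxypropan-2-yl)-7-(3-methylbutanoyl)-5,5-bis(3-methylbut-2-en-1-yl)-2,3-dihydro-1-benzofuran-4(5H)-one | CC(C)=CCC1(CC=C(C)C)C(=O)C2=C(O[C@@H](C(C)(C)O)C2)C(C(=O)CC(C)C)=C1O | target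

**Count**

Total step count: 9.
Longest linear sequence: 7 steps (steps 3, 4, 5, 6, 7, 8, 9, from 6 to 16); the arene branch (steps 1 and 2) joins at step 6.

**Steps most likely to fail**

1. Step 6 (key step). The first allylation may stop at O-allyl ethers or run on to a second allylation at the remaining ring carbon. Ring closure may discriminate poorly between the two faces of the 2-methyl π-allyl complex. Zerovalent palladium may also re-ionise the allylic aryl ether of 11 and erode its enantiomeric purity. The fallback sets out from 5 and returns at 12, so step 7 is then not needed. C-prenylation of 5 with 14 (aq KOH, 0 °C) should give 1-[4-(benzyloxy)-2,6-dihydroxy-3-(3-methylbut-2-en-1-yl)phenyl]-3-methylbutan-1-one F1. Acetylation of both phenols (Ac2O, pyridine, DMAP) should give 5-(benzyloxy)-2-(3-methylbutanoyl)-4-(3-methylbut-2-en-1-yl)-1,3-phenylene diacetate F2. Shi epoxidation with the fructose-type ketone catalyst of the L series (KHSO5, K2CO3 buffer, MeCN/dimethoxymethane/H2O, 0 °C), chosen as the antipode expected to deliver the S epoxide, should give 5-(benzyloxy)-4-{[(2S)-3,3-dimethyloxiran-2-yl]methyl}-2-(3-methylbutanoyl)-1,3-phenylene diacetate F3. K2CO3 in MeOH should then remove both acetates, and the phenoxide beside the chain should open the epoxide at its secondary carbon with inversion (5-exo), giving 12 with the R configuration.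

2. Step 9. O-prenylation may compete with C-prenylation, the second alkylation may lag behind the first or take place at the ring-fusion carbon C3a instead of C5, and prenyl bromide may be lost to methanolysis. The fallback sets out from 13 and returns at 16. Palladium-catalysed dearomative diallylation (Pd(PPh3)4, allyl methyl carbonate, THF, rt), in which the soft π-allyl electrophile reacts at carbon only, should give (2R)-6-hydroxy-2-(2-hydroxypropan-2-yl)-7-(3-methylbutanoyl)-5,5-di(prop-2-en-1-yl)-2,3-dihydro-1-benzofuran-4(5H)-one F4. Double cross-metathesis with 2-methylbut-2-ene (second-generation Grubbs catalyst, RuCl2(=CHPh)(PCy3)(H2IMes), CH2Cl2, 40 °C) should then turn both allyl groups into prenyl groups and give 16.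

3. Step 2. Alkylation may spread to the ortho hydroxyls or to ring carbon, because the phenoxide is ambident and the para preference rests only on acidity and hydrogen bonding. The fallback sets out from 3 and returns at 5. Mitsunobu etherification with benzyl alcohol (PPh3, diisopropyl azodicarboxylate, THF, 0 °C) engages only the most acidic, non-chelated para hydroxyl under neutral conditions and generates no free phenoxide. It makes no new compound (F0).

**Further compounds**

F1 | step 6 | 1-[4-(benzyloxy)-2,6-dihydroxy-3-(3-methylbut-2-en-1-yl)phenyl]-3-methylbutan-1-one | CC(C)CC(=O)c1c(O)cc(OCc2ccccc2)c(CC=C(C)C)c1O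
F2 | step 6 | 5-(benzyloxy)-2-(3-methylbutanoyl)-4-(3-methylbut-2-en-1-yl)-1,3-phenylene diacetate | CC(C)CC(=O)c1c(OC(C)=O)cc(OCc2ccccc2)c(CC=C(C)C)c1OC(C)=O
F3 | step 6 | 5-(benzyloxy)-4-{[(2S)-3,3-dimethyloxiran-2-yl]methyl}-2-(3-methylbutanoyl)-1,3-phenylene diacetate | CC(C)CC(=O)c1c(OC(C)=O)cc(OCc2ccccc2)c(C[C@@H]2OC2(C)C)c1OC(C)=O
F4 | step 9 | (2R)-6-hydroxy-2-(2-hydroxypropan-2-yl)-7-(3-methylbutanoyl)-5,5-di(prop-2-en-1-yl)-2,3-dihydro-1-benzofuran-4(5H)-one | C=CCC1(CC=C)C(=O)C2=C(O[C@@H](C(C)(C)O)C2)C(C(=O)CC(C)C)=C1O
F0 | step 2 | none | none
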